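A small charge of catalyst (20 mol% of the starting material) leaves each turnover as it entered, so I freeze it. The catalysed step is then pseudo-first-order in starting material, beside the first-order side step, and the two divide what they take in a fixed ratio r, a selectivity factor, throughout a run.

I write r = g·λ·a, with λ the catalyst loading, a the charged molarity of starting material, and g a partition constant that varies with temperature. In fractions of the charge, with q the protic impurity per starting material, the target fraction is y = (1 − q)·r/(1 + r). Crystals count inside y.

in all of them: catalyst 20 mol%
- north-east: starting material 0.037 M; protic impurity 1.48 mM; temperature 75 °C; run made earlier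
- east: starting material 0.15 M; protic impurity 1.48 mM; temperature 95 °C; run made earlier
- south-west: starting material 0.074 M; protic impurity 2.2 mM; temperature 75 °C; run made earlier
- midnight: starting material 0.074 M; protic impurity 1.48 mM; temperature 100 °C; time 1.5 h
- dawn: starting material 0.074 M; protic impurity 1.48 mM; temperature 90 °C; time 1.5 h

| run | time / min | target / % | starting material / % |
|---|---|---|---|
| north-east | 12.0 | 57.4 | 3.8 |
| north-east | 40.0 | 59.5 | 0 |
| north-east | 80.0 | 59.7 | 0.2 |
| north-east | 120 | 59.9 | 0.6 |
| east | 15.0 | 66.2 | 0.4 |
| east | 25.0 | 66.2 | 0 |
| east | 40.0 | 65.7 | 0 |
| east | 50.0 | 66.4 | 0.4 |
| south-west | 8.00 | 72.1 | 3.1 |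
| south-west | 20.0 | 74.5 | 0 |
| south-west | 50.0 | 74.5 | 0 |
| south-west | 120 | 74.1 | 0 |

(readings scatter by 0.3 percentage points)

- which of the two there is more of at the end, midnight (side product / target)
- which of the two there is more of at the end, dawn (side product / target)
- how much target is there at the end, in percent of the starting material charged: midnight
- how much target is there at the end, in percent of the starting material charged: dawn

- amounts and yields of target count crystals too
- given per volume of solution although it is solid: crystals
- candidate steps: starting material + catalyst -> catalyst + target; starting material -> side product; crystals <-> target; starting material + protic impurity -> quenched substrate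

1. Time. By hand, it adds nothing once the starting material has gone. The south-west run reads 0% starting material at 20.0 min, and its target moves from 74.5% to 74.1% by 120 min, about the scatter. The new flasks run longer, at 1.5 h, so I read plateaus.

2. Protic impurity. By hand, I let it take its full equivalent as an assumption, so q is 2.00% at midnight and dawn and 2.97% in the south-west run. I subtract it.

3. Catalyst. At 75 °C, the north-east run reads r = 1.66 and the south-west run 3.23. That is twice the ratio for twice the catalyst. So g reads 224 /M and 218 /M.

4. Temperature. The east run at 95 °C reads r = 2.04, so g = 67.9 /M, less than at 75 °C. Dawn at 90 °C lies as far below 95 °C as midnight at 100 °C lies above it, and that gap fits 4 times into the span down to 75 °C. Taking ln g as straight in temperature, each gap is worth a factor 1.34. This gives the partition constant at dawn's temperature, 90.9 /M, and 50.7 /M at midnight.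

5. Reckoning. Dawn has r = 1.35, so more target than side product, with y = 56.2%. Midnight has r = 0.750, so less target, with y = 42.0%.

The forecast, slightly different from my figures, names side product at midnight and target at dawn, with 42.2% and 55.9% of target, reasoning: “The remainder splits between the catalysed route”.

The flasks give 42.1% target against 56.2% side product at midnight, and 55.7% against 42.6% at dawn.

    starting material + catalyst → catalyst + target (k = 46.0 /M/min, Ea = 52.0 kJ/mol)
    starting material → side product (k = 0.520 /min, Ea = 115 kJ/mol)
    crystals ⇌ target, rate k3*(cs3 - [target]) while solid is left; crystals form when [target] > cs3 (solubility = 2.50 mM, k = 1.60 /min)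
    starting material + protic impurity → quenched substrate (k = 33.0 /M/min, Ea = 73.0 kJ/mol)
    (constants at 90 °C)

Dawn's target over side product is 1.31, against my r of 1.35. The neighbour flask is dawn with 12 mol% of catalyst, other charges and the time held. The same partition constant gives r = 0.807, so by hand less target than side product, with y = 43.8%. That flask holds 43.2% target, and its largest share is side product, at 55.0%.

The runs stem from a simulated flask from invented constants, noise included.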